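The route rests on cutting C5–C9 and C2–C3 of the bicyclo[3.3.1]nonane-2,4,9-trione. This exploits the fact that C9 and C2 are two carbonyls on C1 (a prenylmalonate) while C3–C4 is an acetyl group on C5: one alkoxide-mediated operation acylates C5 (ring B: C1, C8, C7, C6, C5, C9) and then C3 (ring A: C1, C2, C3, C4, C5, C9), setting C1 and C5. The precursor is the acyclic methyl ketone–malonate 11, whose C3–C8 chain and C7 stereocentre come from (S)-limonene and whose two prenyl groups are made together by ozonolysis and double Wittig olefination. Bridgehead geranylation, C3 aroylation and deprotection complete the target.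

Key step: step 7

Assumption: the target is a tautomerising β-hydroxy enone drawn with the C2 ketone and the C4 enol, so the regiochemistry of the transient methyl enol ether does not affect the final product; (S)-limonene of high enantiomeric purity is taken, and its stereocentre (C7 of the target) is never a reacting centre.

Step 1
Reactants: 1 (S)-limonene
Product: 2 (S)-α-terpinyl chloride, (4S)-4-(2-chloropropan-2-yl)-1-methylcyclohex-1-ene
Conditions: dry HCl (1.0 equiv), CH2Cl2, −20 °C
Reagents that add atoms: hydrogen chloride, Cl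
Why: Markovnikov hydrochlorination in which the 1,1-disubstituted isopropenyl alkene is protonated in preference to the ring alkene and the tertiary ion pair collapses at once, so the ring stereocentre is not touched.

Step 2
Reactants: 3 dimethyl malonate
Product: 4 methyl 3-methoxy-3-(trimethylsilyloxy)prop-2-enoate (ketene silyl acetal, E/Z mixture)
Conditions: TMSOTf, Et3N, Et2O, 0 °C
Reagents that add atoms: trimethylsilyl trifluoromethanesulfonate, C[Si](C)(C)OS(=O)(=O)C(F)(F)F
Why: Soft enolisation and O-silylation of the malonate gives the neutral π-nucleophile needed for a cationic alkylation.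

Step 3
Reactants: 2 (S)-α-terpinyl chloride, 4 ketene silyl acetal
Product: 5 dimethyl 2-{2-[(1S)-4-methylcyclohex-3-en-1-yl]propan-2-yl}propanedioate
Conditions: ZnCl2 (20 mol%), 4 (1.5 equiv), CH2Cl2, −30 °C→0 °C; aq. NaHCO3
Reagents that add atoms: none
Why: Lewis-acid-mediated SN1 tert-alkylation of a ketene silyl acetal (Mukaiyama-type alkylation), in which ZnCl2 reversibly ionises the tertiary chloride and the nucleophile captures the ion pair to form the quaternary carbon C8, low temperature and excess nucleophile keeping capture ahead of hydride shift from the neighbouring stereocentre.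

Step 4
Reactants: 5 terpinyl malonate, 6 allyl bromide
Product: 7 dimethyl 2-{2-[(1S)-4-methylcyclohex-3-en-1-yl]propan-2-yl}-2-(prop-2-en-1-yl)propanedioate
Conditions: NaH, DMF, 0 °C→50 °C
Reagents that add atoms: none
Why: SN2 alkylation of the malonate enolate by an unhindered allylic halide makes C1 quaternary, which removes the acidic malonate C–H before the ylide step and installs the alkene that becomes the C1 prenyl group.

Step 5
Reactants: 7 allyl terpinyl malonate
Product: 9 dimethyl 2-[(3S)-2-methyl-6-oxo-3-(2-oxoethyl)heptan-2-yl]-2-(2-oxoethyl)propanedioate, via bis-ozonide 8 (not isolated)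
Conditions: O3, CH2Cl2, −78 °C; then PPh3, −78 °C→rt
Reagents that add atoms: ozone, [O-][O+]=O
Why: Ozonolysis (Criegee mechanism) with reductive work-up opens the ring alkene to the methyl ketone and one aldehyde and cuts the allyl group to the second aldehyde, the esters and the stereocentre being inert.

Step 6
Reactants: 9 keto dialdehyde, 10 isopropyltriphenylphosphonium iodide
Product: 11 dimethyl 2-[(3S)-2-methyl-3-(3-methylbut-2-en-1-yl)-6-oxoheptan-2-yl]-2-(3-methylbut-2-en-1-yl)propanedioate
Conditions: 10 (2.2 equiv), n-BuLi, THF, 0 °C; then 9, −78 °C→0 °C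
Reagents that add atoms: none
Why: Wittig olefination in which the hindered non-stabilised isopropylidene ylide reacts with the two aldehydes far faster than with the methyl ketone or the neopentyl esters, forming both prenyl groups at once with no alkene geometry to control.

Step 7
Reactants: 11 keto malonate
Product: 13 (1R,5S,7R)-4-hydroxy-8,8-dimethyl-1,7-bis(3-methylbut-2-en-1-yl)bicyclo[3.3.1]non-3-ene-2,9-dione, via monocyclic diketo ester 12 (not isolated)
Conditions: KOtBu (2.5 equiv), t-BuOH (5 equiv), THF, 0 °C→rt, then 65 °C; 1 M HCl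
Reagents that add atoms: none
Why: KOtBu equilibrates the ketone enolates of 11, the C5 enolate adds to one malonate ester and expels methoxide (Claisen condensation) to give the potassium diketonate of 12, and on heating this is in equilibrium, through the t-BuOH proton shuttle, with its minor acetyl-methyl (C3) enolate still bearing C5–H, which adds to the axial C1 ester (Dieckmann-type closure) to give the trione, held as its C2–C3–C4 enolate. The closest known reactions are the Claisen cyclisation of ε-keto esters to 2-acylcyclohexanones and the acetyl-to-ester Dieckmann closure that gives bicyclo[3.3.1]nonane-2,4,9-triones. Ring B closes by 6-exo-trig attack of C5 on C9 and ring A by 6-exo-trig attack of C3 on C2. C1 is set in the first closure by the choice between the two diastereotopic esters in a chair transition state with the C7 and C1 prenyl groups equatorial and the spectator ester axial, and C5 is set because it remains an epimerisable methine and only the epimer with the acetyl group axial, cis to the C1 ester, can bridge. The step needs acylation of C5 before C3, which is secured because attack by C3 would form an eight-membered ring, and it needs the second enolate to form while C5 is tetrahedral, which is why an alkoxide/alcohol system is used and not an amide base: a C3,C5-dianion is planar at C5 and could only close to an anti-Bredt bridgehead enolate.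

Step 8
Reactants: 13 bicyclic trione enol
Product: 14 (1R,5S,7R)-4-methoxy-8,8-dimethyl-1,7-bis(3-methylbut-2-en-1-yl)bicyclo[3.3.1]non-3-ene-2,9-dione
Conditions: Me2SO4, K2CO3, acetone, rt
Reagents that add atoms: dimethyl sulfate, COS(=O)(=O)OC
Why: O-Alkylation of the vinylogous acid enolate by a hard methylating agent should take place at O4, the oxygen remote from the quaternary C1, and gives the vinylogous ester that masks the acidic triketone for the two lithiations.

Step 9
Reactants: 14 methyl enol ether, 15 geranyl bromide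
Product: 17 (1R,5S,7R)-5-[(2E)-3,7-dimethylocta-2,6-dien-1-yl]-4-methoxy-8,8-dimethyl-1,7-bis(3-methylbut-2-en-1-yl)bicyclo[3.3.1]non-3-ene-2,9-dione, via C5-lithio enol ether 16 (not isolated)
Conditions: LiN(iPr)2, THF, −78 °C; then 15, −78 °C→−20 °C
Reagents that add atoms: none
Why: Bridgehead lithiation–alkylation known for this ring system, in which the C5–H flanked by the C9 ketone and the vinylogous ester is removed to a pyramidal carbanion that cannot invert and is alkylated by SN2 on the allylic bromide, so the (E)-geranyl group takes the place of hydrogen with retention.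

Step 10
Reactants: 18 3,4-dihydroxybenzoic acid
Product: 19 tert-butyldimethylsilyl 3,4-bis[(tert-butyldimethylsilyl)oxy]benzoate
Conditions: TBSCl (3.3 equiv), imidazole, DMF, rt
Reagents that add atoms: tert-butyldimethylsilyl chloride, CC(C)(C)[Si](C)(C)Cl
Why: Imidazole-promoted silylation turns both phenols into silyl ethers and the acid into its silyl ester, which protects the catechol in a form that hydroxide or fluoride removes.

Step 11
Reactants: 19 tris-silyl protocatechuate
Product: 20 3,4-bis[(tert-butyldimethylsilyl)oxy]benzoyl chloride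
Conditions: (COCl)2, DMF (cat.), CH2Cl2, 0 °C→rt
Reagents that add atoms: oxalyl chloride, ClC(=O)C(Cl)=O
Why: Vilsmeier-type chlorination converts the silyl ester directly into the acid chloride under neutral conditions that leave the aryl silyl ethers intact.

Step 12
Reactants: 17 C5-geranyl enol ether, 20 aroyl chloride
Product: 22 (1S,5S,7R)-3-{3,4-bis[(tert-butyldimethylsilyl)oxy]benzoyl}-5-[(2E)-3,7-dimethylocta-2,6-dien-1-yl]-4-methoxy-8,8-dimethyl-1,7-bis(3-methylbut-2-en-1-yl)bicyclo[3.3.1]non-3-ene-2,9-dione, via C3-lithio enol ether 21 (not isolated)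
Conditions: LiTMP (lithium 2,2,6,6-tetramethylpiperidide), THF, −78 °C; then 20, −78 °C→−40 °C
Reagents that add atoms: none
Why: With both bridgeheads quaternary the only acidic site is the vinylic C3–H between the C2 carbonyl and the C4 methoxy group, and its lithiation by the hindered amide followed by C-acylation with the acid chloride is the established way to 3-aroyl derivatives of this ring system.

Step 13
Reactants: 22 protected aroyl enol ether
Product: 23 target, (1S,5S,7R)-3-(3,4-dihydroxybenzoyl)-5-[(2E)-3,7-dimethylocta-2,6-dien-1-yl]-4-hydroxy-8,8-dimethyl-1,7-bis(3-methylbut-2-en-1-yl)bicyclo[3.3.1]non-3-ene-2,9-dione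
Conditions: LiOH, H2O/1,4-dioxane (degassed), Ar, 90 °C; then 1 M HCl
Reagents that add atoms: lithium hydroxide, [Li+].[OH-]
Why: Hydroxide cleaves the vinylogous methyl ester by addition–elimination at C4 and the two aryl silyl ethers by attack at silicon, no stereocentre being involved and exclusion of oxygen protecting the catecholate.

Compound list

1 | (S)-limonene, (4S)-1-methyl-4-(prop-1-en-2-yl)cyclohex-1-ene | CC1=CC[C@H](CC1)C(C)=C | starting material
2 | (S)-α-terpinyl chloride, (4S)-4-(2-chloropropan-2-yl)-1-methylcyclohex-1-ene | CC1=CC[C@H](CC1)C(C)(C)Cl | intermediate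
3 | dimethyl malonate | COC(=O)CC(=O)OC | starting material
4 | methyl 3-methoxy-3-(trimethylsilyloxy)prop-2-enoate (E/Z mixture) | COC(=O)C=C(OC)O[Si](C)(C)C | intermediate
5 | dimethyl 2-{2-[(1S)-4-methylcyclohex-3-en-1-yl]propan-2-yl}propanedioate | CC1=CC[C@H](CC1)C(C)(C)C(C(=O)OC)C(=O)OC | intermediate
6 | allyl bromide | C=CCBr | starting material
7 | dimethyl 2-{2-[(1S)-4-methylcyclohex-3-en-1-yl]propan-2-yl}-2-(prop-2-en-1-yl)propanedioate | CC1=CC[C@H](CC1)C(C)(C)C(CC=C)(C(=O)OC)C(=O)OC | intermediate
8 | bis-ozonide of 7 (two 1,2,4-trioxolanes, mixture of diastereomers at the new centres) | CC12CC[C@@H](CC(O1)OO2)C(C)(C)C(CC1OCOO1)(C(=O)OC)C(=O)OC | intermediate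
9 | dimethyl 2-[(3S)-2-methyl-6-oxo-3-(2-oxoethyl)heptan-2-yl]-2-(2-oxoethyl)propanedioate | CC(=O)CC[C@@H](CC=O)C(C)(C)C(CC=O)(C(=O)OC)C(=O)OC | intermediate
10 | isopropyltriphenylphosphonium iodide | CC(C)[P+](c1ccccc1)(c1ccccc1)c1ccccc1.[I-] | starting material
11 | dimethyl 2-[(3S)-2-methyl-3-(3-methylbut-2-en-1-yl)-6-oxoheptan-2-yl]-2-(3-methylbut-2-en-1-yl)propanedioate | CC(=O)CC[C@@H](CC=C(C)C)C(C)(C)C(CC=C(C)C)(C(=O)OC)C(=O)OC | intermediate
12 | methyl (1S,5R)-3-acetyl-6,6-dimethyl-1,5-bis(3-methylbut-2-en-1-yl)-2-oxocyclohexane-1-carboxylate (C3 epimerisable, present as its potassium enolate) | CC(=O)C1C[C@@H](CC=C(C)C)C(C)(C)[C@](CC=C(C)C)(C(=O)OC)C1=O | intermediate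
13 | (1R,5S,7R)-4-hydroxy-8,8-dimethyl-1,7-bis(3-methylbut-2-en-1-yl)bicyclo[3.3.1]non-3-ene-2,9-dione (C7 prenyl equatorial on chair ring B) | [C@H]12C[C@@H](CC=C(C)C)C(C)(C)[C@](CC=C(C)C)(C(=O)C=C1O)C2=O | intermediate
14 | (1R,5S,7R)-4-methoxy-8,8-dimethyl-1,7-bis(3-methylbut-2-en-1-yl)bicyclo[3.3.1]non-3-ene-2,9-dione | [C@H]12C[C@@H](CC=C(C)C)C(C)(C)[C@](CC=C(C)C)(C(=O)C=C1OC)C2=O | intermediate
15 | geranyl bromide, (2E)-1-bromo-3,7-dimethylocta-2,6-diene | CC(C)=CCC/C(C)=C/CBr | starting material
16 | C5-lithio derivative of 14 (bridgehead organolithium) | [Li][C@]12C[C@@H](CC=C(C)C)C(C)(C)[C@](CC=C(C)C)(C(=O)C=C1OC)C2=O | intermediate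
17 | (1R,5S,7R)-5-[(2E)-3,7-dimethylocta-2,6-dien-1-yl]-4-methoxy-8,8-dimethyl-1,7-bis(3-methylbut-2-en-1-yl)bicyclo[3.3.1]non-3-ene-2,9-dione | CC(C)=CCC/C(C)=C/C[C@]12C[C@@H](CC=C(C)C)C(C)(C)[C@](CC=C(C)C)(C(=O)C=C1OC)C2=O | intermediate
18 | 3,4-dihydroxybenzoic acid | OC(=O)c1ccc(O)c(O)c1 | starting material
19 | tert-butyldimethylsilyl 3,4-bis[(tert-butyldimethylsilyl)oxy]benzoate | CC(C)(C)[Si](C)(C)OC(=O)c1ccc(O[Si](C)(C)C(C)(C)C)c(O[Si](C)(C)C(C)(C)C)c1 | intermediate
20 | 3,4-bis[(tert-butyldimethylsilyl)oxy]benzoyl chloride | ClC(=O)c1ccc(O[Si](C)(C)C(C)(C)C)c(O[Si](C)(C)C(C)(C)C)c1 | intermediate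
21 | C3-lithio derivative of 17 (vinyllithium) | CC(C)=CCC/C(C)=C/C[C@]12C[C@@H](CC=C(C)C)C(C)(C)[C@](CC=C(C)C)(C(=O)C([Li])=C1OC)C2=O | intermediate
22 | (1S,5S,7R)-3-{3,4-bis[(tert-butyldimethylsilyl)oxy]benzoyl}-5-[(2E)-3,7-dimethylocta-2,6-dien-1-yl]-4-methoxy-8,8-dimethyl-1,7-bis(3-methylbut-2-en-1-yl)bicyclo[3.3.1]non-3-ene-2,9-dione | CC(C)=CCC/C(C)=C/C[C@]12C[C@@H](CC=C(C)C)C(C)(C)[C@](CC=C(C)C)(C(=O)C(C(=O)c3ccc(O[Si](C)(C)C(C)(C)C)c(O[Si](C)(C)C(C)(C)C)c3)=C1OC)C2=O | intermediate
23 | (1S,5S,7R)-3-(3,4-dihydroxybenzoyl)-5-[(2E)-3,7-dimethylocta-2,6-dien-1-yl]-4-hydroxy-8,8-dimethyl-1,7-bis(3-methylbut-2-en-1-yl)bicyclo[3.3.1]non-3-ene-2,9-dione | CC(C)=CCC/C(C)=C/C[C@]12C[C@@H](CC=C(C)C)C(C)(C)[C@](CC=C(C)C)(C(=O)C(C(=O)c3ccc(O)c(O)c3)=C1O)C2=O | target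

Total step count: 13. Longest linear sequence: 10 steps (1 → 2 → 5 → 7 → 9 → 11 → 13 → 14 → 17 → 22 → 23; steps 1, 3, 4, 5, 6, 7, 8, 9, 12, 13).

Steps most likely to fail

1. Step 7. The closure of ring A may stall, because the base rests on the stabilised C4–C5–C9 diketonate of 12 and the reactive C3 enolate is only a minor partner, so that intermolecular condensation or cleavage can overtake it on long heating. In addition, the discrimination between the two ester groups in the ring B closure may be incomplete, which would carry material into the C1-epimeric series. Fallback, setting out from 11 and returning at 17: the condensation is stopped after ring B (KOtBu, 1.2 equiv, THF, 0 °C, acidic quench) and the diketo ester 12 is isolated. C-Alkylation of its diketonate at C5 with geranyl bromide 15 (K2CO3, acetone), expected anti to the axial C1 ester, should give methyl (1S,3S,5R)-3-acetyl-3-[(2E)-3,7-dimethylocta-2,6-dien-1-yl]-6,6-dimethyl-1,5-bis(3-methylbut-2-en-1-yl)-2-oxocyclohexane-1-carboxylate F1. With C5 quaternary the acetyl methyl is the only enolisable site, and KOtBu (THF, 0 °C to rt) should effect the acetyl-to-ester Dieckmann closure known for such substrates, giving (1R,5S,7R)-5-[(2E)-3,7-dimethylocta-2,6-dien-1-yl]-4-hydroxy-8,8-dimethyl-1,7-bis(3-methylbut-2-en-1-yl)bicyclo[3.3.1]non-3-ene-2,9-dione F2. O-Methylation (Me2SO4, K2CO3, acetone) then gives 17, and the bridgehead lithiation is no longer needed.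

2. Step 3. After ionisation of 2, a 1,2-hydride shift from the ring stereocentre to the cationic carbon, or loss of a proton, may compete with capture by the weakly nucleophilic malonate ketene acetal, which would erode enantiomeric purity and yield. Fallback, setting out from 1 and returning at 5, in which the quaternary carbon is made by conjugate addition and no cation is formed next to the stereocentre: epoxidation of the ring alkene of 1 (mCPBA, CH2Cl2, 0 °C) gives (4S)-limonene 1,2-oxide F3. Ozonolysis of its isopropenyl group (O3, CH2Cl2, −78 °C; PPh3) gives the keto epoxide (4S)-4-acetyl-1-methyl-7-oxabicyclo[4.1.0]heptane F4. Deoxygenation (Zn, NaI, NaOAc, AcOH) restores the alkene in 1-[(1S)-4-methylcyclohex-3-en-1-yl]ethan-1-one F5. Knoevenagel condensation with 3 (TiCl4, pyridine, THF, 0 °C, kept cold to spare the α-stereocentre) gives dimethyl 2-{1-[(1S)-4-methylcyclohex-3-en-1-yl]ethylidene}propanedioate F6. Copper-catalysed 1,4-addition (MeMgBr, CuI cat., THF, −20 °C) then gives 5.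

3. Step 9. Deprotonation may take place at the vinylic C3–H instead of the C5 bridgehead, or the two lithio species may exchange before alkylation, leading to C3 geranylation or recovered 14. Fallback, setting out from 14 and returning at 17, with C3 blocked as a vinylsilane: LiN(iPr)2 in the presence of TMSCl (in situ quench, THF, −78 °C) should give (1S,5S,7R)-4-methoxy-8,8-dimethyl-1,7-bis(3-methylbut-2-en-1-yl)-3-(trimethylsilyl)bicyclo[3.3.1]non-3-ene-2,9-dione F7. A second treatment with LiN(iPr)2 can then only remove the bridgehead hydrogen, and geranyl bromide 15 gives (1S,5S,7R)-5-[(2E)-3,7-dimethylocta-2,6-dien-1-yl]-4-methoxy-8,8-dimethyl-1,7-bis(3-methylbut-2-en-1-yl)-3-(trimethylsilyl)bicyclo[3.3.1]non-3-ene-2,9-dione F8. Desilylation (TBAF, THF, 0 °C) gives 17.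

Further compounds

F1 | step 7 | methyl (1S,3S,5R)-3-acetyl-3-[(2E)-3,7-dimethylocta-2,6-dien-1-yl]-6,6-dimethyl-1,5-bis(3-methylbut-2-en-1-yl)-2-oxocyclohexane-1-carboxylate | CC(=O)[C@]1(C/C=C(\C)CCC=C(C)C)C[C@@H](CC=C(C)C)C(C)(C)[C@](CC=C(C)C)(C(=O)OC)C1=O
F2 | step 7 | (1R,5S,7R)-5-[(2E)-3,7-dimethylocta-2,6-dien-1-yl]-4-hydroxy-8,8-dimethyl-1,7-bis(3-methylbut-2-en-1-yl)bicyclo[3.3.1]non-3-ene-2,9-dione | CC(C)=CCC/C(C)=C/C[C@]12C[C@@H](CC=C(C)C)C(C)(C)[C@](CC=C(C)C)(C(=O)C=C1O)C2=O
F3 | step 3 | (4S)-limonene 1,2-oxide, (4S)-1-methyl-4-(prop-1-en-2-yl)-7-oxabicyclo[4.1.0]heptane (cis/trans mixture) | CC12CC[C@@H](CC1O2)C(C)=C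
F4 | step 3 | (4S)-4-acetyl-1-methyl-7-oxabicyclo[4.1.0]heptane (cis/trans mixture) | CC12CC[C@@H](CC1O2)C(C)=O
F5 | step 3 | 1-[(1S)-4-methylcyclohex-3-en-1-yl]ethan-1-one | CC1=CC[C@H](CC1)C(C)=O
F6 | step 3 | dimethyl 2-{1-[(1S)-4-methylcyclohex-3-en-1-yl]ethylidene}propanedioate | CC1=CC[C@H](CC1)C(C)=C(C(=O)OC)C(=O)OC
F7 | step 9 | (1S,5S,7R)-4-methoxy-8,8-dimethyl-1,7-bis(3-methylbut-2-en-1-yl)-3-(trimethylsilyl)bicyclo[3.3.1]non-3-ene-2,9-dione | [C@H]12C[C@@H](CC=C(C)C)C(C)(C)[C@](CC=C(C)C)(C(=O)C([Si](C)(C)C)=C1OC)C2=O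
F8 | step 9 | (1S,5S,7R)-5-[(2E)-3,7-dimethylocta-2,6-dien-1-yl]-4-methoxy-8,8-dimethyl-1,7-bis(3-methylbut-2-en-1-yl)-3-(trimethylsilyl)bicyclo[3.3.1]non-3-ene-2,9-dione | CC(C)=CCC/C(C)=C/C[C@]12C[C@@H](CC=C(C)C)C(C)(C)[C@](CC=C(C)C)(C(=O)C([Si](C)(C)C)=C1OC)C2=O
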